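The earlier runs and the new flask were computed with constants of no real substance; scatter was added.

- I decided to read these flasks by dose rather than by the clock, and to keep track of the carrier, charged on starting material at 14 mol% on Wednesday, 22 mol% on Sunday and 10 mol% in the flask. Its forms are spent carrier, fresh carrier and spent catalyst, and counted as catalyst they add up to the charge.

in all of them: starting material 20 mM
- Wednesday's: salt in the second phase 2 equiv; spent carrier 14 mol%; run made earlier
- Sunday's: salt in the second phase 2 equiv; spent carrier 22 mol%; run made earlier
- flask: salt in the second phase 2.00 equiv; spent carrier 10 mol%; time 30 h; volume of the second phase over the first 1.0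

| run | time / h | target / % | starting material / % |
|---|---|---|---|
| Wednesday's | 0.417 | 77.9 | 18.1 |
| Wednesday's | 0.833 | 85.8 | 6.7 |
| Wednesday's | 2.00 | 85.8 | 1.1 |
| Wednesday's | 5.00 | 77.0 | 0.2 |
| Wednesday's | 10.0 | 69.4 | 0 |
| Wednesday's | 25.0 | 60.6 | 0.6 |
| Sunday's | 0.417 | 83.5 | 10.1 |
| Sunday's | 0.833 | 86.8 | 2.9 |
| Sunday's | 2.00 | 82.1 | 0.1 |
| Sunday's | 5.00 | 72.1 | 0 |
| Sunday's | 10.0 | 64.5 | 0 |
| Sunday's | 25.0 | 56.6 | 0.3 |

(standard deviation of a reading: 0.3 percentage points)

- in the second phase: salt in the second phase, spent salt in the second phase; everything else is in the first
- charges count per volume of the first phase; a concentration in a rate is the amount of a species over the volume of its own phase; every rate counts per litre of the first phase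
- the numbers in the tables scatter by 0.3 percentage points (one standard deviation)
- steps under discussion: spent carrier + salt in the second phase <-> fresh carrier + spent salt in the second phase; starting material + fresh carrier -> target + spent carrier; target + fresh carrier <-> isomer of the product + fresh carrier; 2 fresh carrier -> spent catalyst
- the earlier runs hold the two phases in the same ratio of volumes as the flask asked about

- time up to 30 h at which target stands highest
- the amount of target, in percent of the starting material charged, at that time

- First instants: the carrier goes in spent, the salt in the second phase turns it fresh, and starting material turns it back. Starting material, the limiting reagent, falls to 10.1% by 0.417 h on Sunday, lower than Wednesday's 18.1%.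
- Both conversion and isomerisation run on c(fresh carrier), which dies in pairs, termination in the polymer sense. With salt and volumes held as here, and a steady split of the carrier not yet dead between fresh and spent, their progress follows loading times time.
- Middle: Sunday's highest reading, 86.8%, stands at a dose, the loading of carrier times the time, of 0.183 h. Wednesday's equal readings on either side lie at 0.117 h and 0.280 h, and both are lower. At Sunday's peak reading, 10.3% of the charge is neither target nor starting material, and I counted that as isomer.
- End: Wednesday loses 8.8 percentage points from 2.00 h to 5.00 h, then the same from 10.0 h to 25.0 h, so the hourly loss slows.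
- For the flask, at 10 mol%, my dose gave 1.83 h, with a height near that reading of 86.8%, which carries the scatter of 0.3 points.
- The forecast said 1.65 h and 86.9%, earlier than my time, on the ground that “The two runs collapse onto one curve”.

- The flask peaked at 1.60 h with 86.8%, a dose of 0.160 h against my 0.183 h, and 58.6% of its catalyst was then spent catalyst.

    spent carrier + salt in the second phase ⇌ fresh carrier + spent salt in the second phase (K = 1.25, k = 11.9 L mol⁻¹ s⁻¹)
    starting material + fresh carrier → target + spent carrier (k = 0.786 L mol⁻¹ s⁻¹)
    target + fresh carrier ⇌ isomer of the product + fresh carrier, rate k3*[target]*[fresh carrier] forward; the back reaction follows from the equilibrium constant (K = 2.40, k = 0.0347 L mol⁻¹ s⁻¹)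
    2 fresh carrier → spent catalyst (k = 0.162 L mol⁻¹ s⁻¹)

- A neighbouring flask of the same recipe, read at 12 h, has a dose of 1.20 h. That lies between Sunday at 5.00 h, dose 1.10 h, and Wednesday at 10.0 h, dose 1.40 h, whose readings are 72.1% and 69.4%. The neighbour holds 71.2% of target.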